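**Retrosynthetic overview**
- Ring B is closed last, by joining the acetyl CH3 of ring A to the chloro-bearing enone carbon (C10–C10a); this gives the 10-CH2/9-C=O unit directly. Just before that, the C2 methoxy group is put on the enaminone C–H (iodination, then Cu-mediated C–O coupling).
- The pyrrolidine/oxazolidine N,O-acetal comes from a γ-hydroxy vinylogous ester (ring C quinol) and 1,2-oxazinane: N adds at C3 with loss of methoxide, the six-membered N–O ring is cut and reclosed as the five-membered hemiaminal, and the C4 hydroxyl captures the iminium.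
- Enabling feature: the pyrrolidine CH bonded to both N and O is at the aldehyde oxidation level, and its O is the tertiary C4–O of ring C next to the N-bearing enaminone carbon C3. An N–O bond in a 1,2-oxazinane stores this oxidation level, and the vinylogous acyl group on N turns N into a leaving group.
- The aryl quinol comes from a bromo-enone quinol and an aryl boronate (Suzuki). The quinol comes from a flat tetrasubstituted phenol by catalytic enantioselective hydrative para-dearomatization, which sets the quaternary carbinol centre.
- Order of ring formation: ring C (dearomatized arene), ring A attached, pyrrolidine (by contraction of the oxazinane) together with the oxazolidine, then ring B.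

Key step: step 7

Remark: locants are those of the phenanthrene core of the target (C1 dienone C=O, C2 OMe, C3 N, C4 C(CH3)–O, C4a/C10a ring-fusion alkene, C8 OH, C9 aryl C=O, C10 CH2); the target is taken in the written 9-keto/10-CH2 form, which is the constitution that the last step creates.

**Step 1**
Reactants: 1 1-bromo-3-methoxy-2-methylbenzene
Product: 3 3-bromo-5-methoxy-4-methylphenol, via aryl pinacol boronate 2 (not isolated)
Conditions: [Ir(OMe)(cod)]2 (1.5 mol %), dtbpy (3 mol %), B2pin2 (0.6 equiv), THF, 80 °C; then Oxone, acetone–H2O, 23 °C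
Reagents that add atoms: potassium peroxymonosulfate (Oxone), [K+].[O-]S(=O)(=O)OO
Why: Iridium-catalysed C–H borylation is sterically governed and should take the only C–H without an ortho substituent (meta to Br and OMe, para to CH3), and Oxone then oxidises the C–B bond to the phenol in the same flask (one-pot C–H borylation/oxidation).

**Step 2**
Reactants: 3 3-bromo-5-methoxy-4-methylphenol
Product: 4 3-bromo-2-chloro-5-methoxy-4-methylphenol
Conditions: NCS (1.05 equiv), MeCN, 0 → 23 °C
Reagents that add atoms: N-chlorosuccinimide, O=C1CCC(=O)N1Cl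
Why: Electrophilic aromatic chlorination of the phenol should go to the ortho carbon that is also para to the methoxy group, because the para position is blocked by CH3 and the other ortho carbon lies between the two oxygen substituents.

**Step 3**
Reactants: 4 3-bromo-2-chloro-5-methoxy-4-methylphenol
Product: 5 (4S)-3-bromo-2-chloro-4-hydroxy-5-methoxy-4-methylcyclohexa-2,5-dien-1-one
Conditions: C2-symmetric chiral aryl iodide of the 2-iodoresorcinol bis(lactamide) type (10 mol %, antipode chosen to give 4S), mCPBA (1.3 equiv), MeCN–H2O (9:1), −10 °C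
Reagents that add atoms: water, O
Why: Chiral aryl-λ3-iodane-catalysed hydrative para-dearomatization of a 4-alkylphenol (enantioselective oxidative dearomatization), in which water attacks the methyl-bearing para carbon of the iodane-bound phenol to give a vinylogous ester and the chiral iodane differentiates the two faces, so that the quaternary carbinol centre is set as (S), the spatial arrangement that becomes (R) in the target once aryl replaces Br.

**Step 4**
Reactants: 6 1-(2,6-dihydroxy-4-methoxyphenyl)ethan-1-one
Product: 7 2-acetyl-3-hydroxy-5-methoxyphenyl trifluoromethanesulfonate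
Conditions: Tf2O (1.0 equiv), pyridine, CH2Cl2, −40 → 0 °C
Reagents that add atoms: trifluoromethanesulfonic anhydride, O=S(=O)(OS(=O)(=O)C(F)(F)F)C(F)(F)F
Why: Mono-sulfonylation of a symmetrical 2,6-dihydroxyaryl ketone, since after the first triflation the remaining OH is locked in the hydrogen bond to the acetyl group and should resist a second one.

**Step 5**
Reactants: 7 2-acetyl-3-hydroxy-5-methoxyphenyl trifluoromethanesulfonate
Product: 8 1-[2-hydroxy-4-methoxy-6-(4,4,5,5-tetramethyl-1,3,2-dioxaborolan-2-yl)phenyl]ethan-1-one
Conditions: B2pin2, Pd(dppf)Cl2 (5 mol %), KOAc, 1,4-dioxane, 80 °C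
Reagents that add atoms: bis(pinacolato)diboron, CC1(C)OB(OC1(C)C)B1OC(C)(C)C(C)(C)O1
Why: Miyaura borylation of an aryl triflate activated by the ortho acetyl group, with KOAc too weak a base to engage the hydrogen-bonded phenol or the ketone.

**Step 6**
Reactants: 5 (4S)-3-bromo-2-chloro-4-hydroxy-5-methoxy-4-methylcyclohexa-2,5-dien-1-one and 8 1-[2-hydroxy-4-methoxy-6-(4,4,5,5-tetramethyl-1,3,2-dioxaborolan-2-yl)phenyl]ethan-1-one
Product: 9 (4R)-3-(2-acetyl-3-hydroxy-5-methoxyphenyl)-2-chloro-4-hydroxy-5-methoxy-4-methylcyclohexa-2,5-dien-1-one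
Conditions: Pd(OAc)2 (5 mol %), SPhos (10 mol %), K3PO4, toluene–H2O (10:1), 50 °C
Reagents that add atoms: none
Why: Suzuki–Miyaura coupling at the β-bromo enone C–Br bond, which should undergo oxidative addition far faster than the α C–Cl bond, leaving the stereocentre untouched (the descriptor changes from S to R only because aryl replaces Br) and giving a mixture of atropisomers about the new aryl–alkenyl bond that converges in step 10.

**Step 7**
Reactants: 9 (4R)-3-(2-acetyl-3-hydroxy-5-methoxyphenyl)-2-chloro-4-hydroxy-5-methoxy-4-methylcyclohexa-2,5-dien-1-one and 10 1,2-oxazinane hydrochloride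
Product: 14 (3aS,4aR)-5-(2-acetyl-3-hydroxy-5-methoxyphenyl)-6-chloro-4a-methyl-2,3,3a,4a-tetrahydro-1H-pyrrolo[2,1-b][1,3]benzoxazol-7-one, via oxazinanyl enaminone 11 (not isolated), via amino aldehyde 12 (not isolated), via pyrrolidine hemiaminal 13 (not isolated)
Conditions: 10 (1.5 equiv), KHMDS (6.5 equiv), THF, −78 → 23 °C; then AcOH (excess), CSA (10 mol %), 23 °C
Reagents that add atoms: none
Why: Proposed new method: the N-potassio hydroxylamine adds to C3 of the γ-hydroxy vinylogous ester and expels methoxide (addition–elimination, giving 11), after which base (excess amide or the neighbouring C4 alkoxide) removes an O–CH2 proton antiperiplanar to the N–O bond and the vinylogous-amide nitrogen leaves as the anion, an E2 fragmentation of Kornblum–DeLaMare type whose closest precedents are the base-induced loss of formaldehyde from N-methoxy-N-methyl amides and the base-promoted 1,2-oxazine-to-pyrrole conversion, so that the six-membered 1,2-oxazinane opens to amino aldehyde 12. The nitrogen anion recloses on the aldehyde by 5-exo-trig addition, which contracts the ring to the pyrrolidine hemiaminal 13 with the N–O bond acting as the internal oxidant for the aminal carbon. On acidification the hemiaminal ionises to a vinylogous N-acyliminium ion and the tertiary C4–OH closes the oxazolidine by 5-endo-trig capture of the iminium, the usual mode of oxazolidine formation. The new N,O-acetal centre is set under thermodynamic control, because both hemiaminal epimers pass through the same planar iminium and the reversible closure should settle on the (S) isomer with the pyrrolidine CH2 anti to the C4 methyl (aminal H syn to CH3), the fixed (R) quaternary centre being the controlling element. The step needs N–O cleavage toward the O–CH2 side and not the N–CH2 side, which the much better leaving ability of the delocalised vinylogous-amide anion over an alkoxide should secure, and amine attack at C3 and not at the carbonyl groups or the aryl-blocked β-carbon of the chloro enone, which the methoxide leaving group and the reversibility of 1,2-addition should secure.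

**Step 8**
Reactants: 14 (3aS,4aR)-5-(2-acetyl-3-hydroxy-5-methoxyphenyl)-6-chloro-4a-methyl-2,3,3a,4a-tetrahydro-1H-pyrrolo[2,1-b][1,3]benzoxazol-7-one
Product: 15 (3aS,4aR)-5-(2-acetyl-3-hydroxy-5-methoxyphenyl)-6-chloro-8-iodo-4a-methyl-2,3,3a,4a-tetrahydro-1H-pyrrolo[2,1-b][1,3]benzoxazol-7-one
Conditions: NIS (1.05 equiv), CH2Cl2, −20 → 0 °C
Reagents that add atoms: N-iodosuccinimide, O=C1CCC(=O)N1I
Why: Electrophilic iodination at the α-carbon of the enaminone (C2–H), the only strongly nucleophilic sp2 C–H because the nitrogen lone pair feeds it, which should outpace iodination of the acyl-deactivated phenol ring at low temperature.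

**Step 9**
Reactants: 15 (3aS,4aR)-5-(2-acetyl-3-hydroxy-5-methoxyphenyl)-6-chloro-8-iodo-4a-methyl-2,3,3a,4a-tetrahydro-1H-pyrrolo[2,1-b][1,3]benzoxazol-7-one
Product: 16 (3aS,4aR)-5-(2-acetyl-3-hydroxy-5-methoxyphenyl)-6-chloro-8-methoxy-4a-methyl-2,3,3a,4a-tetrahydro-1H-pyrrolo[2,1-b][1,3]benzoxazol-7-one
Conditions: CuI (20 mol %), 3,4,7,8-tetramethyl-1,10-phenanthroline (40 mol %), Cs2CO3, MeOH–toluene, 80 °C
Reagents that add atoms: methanol, CO
Why: Copper-catalysed Ullmann-type C–O coupling of the alkenyl iodide with methanol, in which the alkenyl chloride should stay inert to copper and both stereocentres are stable to base.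

**Step 10**
Reactants: 16 (3aS,4aR)-5-(2-acetyl-3-hydroxy-5-methoxyphenyl)-6-chloro-8-methoxy-4a-methyl-2,3,3a,4a-tetrahydro-1H-pyrrolo[2,1-b][1,3]benzoxazol-7-one
Product: 17 CNP0528850.1 (target)
Conditions: Pd2(dba)3 (5 mol %), XPhos (12 mol %), LiHMDS (3.5 equiv), THF, 60 °C; then AcOH–H2O
Reagents that add atoms: none
Why: Palladium-catalysed intramolecular α-alkenylation of the methyl ketone enolate (as the phenoxide–enolate dianion) with the α-chloro enone should close ring B as a six-membered ring through a seven-membered palladacycle and give the 10-CH2/9-ketone directly, with both atropisomers of 16 reaching the same palladacycle so that the mixture converges and the two stereocentres are not touched.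

**Compound list**
1 | 1-bromo-3-methoxy-2-methylbenzene | COc1cccc(Br)c1C | starting material
2 | 2-(3-bromo-5-methoxy-4-methylphenyl)-4,4,5,5-tetramethyl-1,3,2-dioxaborolane (formed in the flask) | COc1cc(B2OC(C)(C)C(C)(C)O2)cc(Br)c1C | intermediate
3 | 3-bromo-5-methoxy-4-methylphenol | COc1cc(O)cc(Br)c1C | intermediate
4 | 3-bromo-2-chloro-5-methoxy-4-methylphenol | COc1cc(O)c(Cl)c(Br)c1C | intermediate
5 | (4S)-3-bromo-2-chloro-4-hydroxy-5-methoxy-4-methylcyclohexa-2,5-dien-1-one | O=C1C=C(OC)[C@](C)(O)C(Br)=C1Cl | intermediate
6 | 1-(2,6-dihydroxy-4-methoxyphenyl)ethan-1-one | CC(=O)c1c(O)cc(OC)cc1O | starting material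
7 | 2-acetyl-3-hydroxy-5-methoxyphenyl trifluoromethanesulfonate | CC(=O)c1c(O)cc(OC)cc1OS(=O)(=O)C(F)(F)F | intermediate
8 | 1-[2-hydroxy-4-methoxy-6-(4,4,5,5-tetramethyl-1,3,2-dioxaborolan-2-yl)phenyl]ethan-1-one | CC(=O)c1c(O)cc(OC)cc1B1OC(C)(C)C(C)(C)O1 | intermediate
9 | (4R)-3-(2-acetyl-3-hydroxy-5-methoxyphenyl)-2-chloro-4-hydroxy-5-methoxy-4-methylcyclohexa-2,5-dien-1-one (atropisomer mixture) | O=C1C=C(OC)[C@](C)(O)C(c2cc(OC)cc(O)c2C(C)=O)=C1Cl | intermediate
10 | 1,2-oxazinane hydrochloride | Cl.C1CCNOC1 | starting material
11 | (4R)-3-(2-acetyl-3-hydroxy-5-methoxyphenyl)-2-chloro-4-hydroxy-4-methyl-5-(1,2-oxazinan-2-yl)cyclohexa-2,5-dien-1-one (formed in the flask) | O=C1C=C(N2CCCCO2)[C@](C)(O)C(c2cc(OC)cc(O)c2C(C)=O)=C1Cl | intermediate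
12 | (4R)-3-(2-acetyl-3-hydroxy-5-methoxyphenyl)-2-chloro-4-hydroxy-4-methyl-5-[(4-oxobutyl)amino]cyclohexa-2,5-dien-1-one (formed in the flask) | O=C1C=C(NCCCC=O)[C@](C)(O)C(c2cc(OC)cc(O)c2C(C)=O)=C1Cl | intermediate
13 | (4R)-3-(2-acetyl-3-hydroxy-5-methoxyphenyl)-2-chloro-4-hydroxy-5-(2-hydroxypyrrolidin-1-yl)-4-methylcyclohexa-2,5-dien-1-one (both hemiaminal epimers; formed in the flask) | O=C1C=C(N2CCCC2O)[C@](C)(O)C(c2cc(OC)cc(O)c2C(C)=O)=C1Cl | intermediate
14 | (3aS,4aR)-5-(2-acetyl-3-hydroxy-5-methoxyphenyl)-6-chloro-4a-methyl-2,3,3a,4a-tetrahydro-1H-pyrrolo[2,1-b][1,3]benzoxazol-7-one | O=C1C=C2N3CCC[C@@H]3O[C@]2(C)C(c2cc(OC)cc(O)c2C(C)=O)=C1Cl | intermediate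
15 | (3aS,4aR)-5-(2-acetyl-3-hydroxy-5-methoxyphenyl)-6-chloro-8-iodo-4a-methyl-2,3,3a,4a-tetrahydro-1H-pyrrolo[2,1-b][1,3]benzoxazol-7-one | O=C1C(I)=C2N3CCC[C@@H]3O[C@]2(C)C(c2cc(OC)cc(O)c2C(C)=O)=C1Cl | intermediate
16 | (3aS,4aR)-5-(2-acetyl-3-hydroxy-5-methoxyphenyl)-6-chloro-8-methoxy-4a-methyl-2,3,3a,4a-tetrahydro-1H-pyrrolo[2,1-b][1,3]benzoxazol-7-one | COC1=C2N3CCC[C@@H]3O[C@]2(C)C(c2cc(OC)cc(O)c2C(C)=O)=C(Cl)C1=O | intermediate
17 | CNP0528850.1: 8-hydroxy-2,6-dimethoxy-4-methyl-10H-phenanthrene-1,9-dione core whose C3–N and C4–O are bridged by the pyrrolidine N,O-acetal carbon; (R) at the methyl-bearing C–O carbon, (S) at the N,O-acetal carbon | COC1=C2N3CCC[C@@H]3O[C@]2(C)C2=C(CC(=O)c3c(O)cc(OC)cc32)C1=O | target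

**Step count and risks**
Total step count: 10. Longest linear sequence: 8 steps (1, 2, 3, 6, 7, 8, 9, 10); steps 4 and 5 make the ring A partner.

Steps most likely to fail:

1. Step 7 (Proposed new method). The base-induced N–O fragmentation may be outrun by reversal of the amine addition, by cleavage on the N–CH2 side, or by aldol reactions of the liberated aldehyde, so that the oxazinane is not converted cleanly into the hemiaminal. The fallback sets out from 9 and comes back at 14. Heating 9 with commercial 4-aminobutanal diethyl acetal (NCCCC(OCC)OCC) and Et3N in EtOH should give, by the same addition–elimination at C3, the secondary enaminone acetal F1. Mild aqueous acid (AcOH–THF–H2O, then catalytic CSA) should then unmask the aldehyde, which closes on the enaminone nitrogen to hemiaminal 13 and on to 14 under the same thermodynamic control. Both operations are known reaction types (vinylogous ester aminolysis, acetal hydrolysis with N,O-acetal formation), and the pyrrolidine is then made by cyclisation of a 4-aminobutanal equivalent.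

2. Step 3. Facial discrimination may be poor when water attacks the iodane-activated phenol intermolecularly at the para carbon, which would give low enantiomeric purity. The fallback sets out from 4 and comes back at 5. Oxidation with PhI(OAc)2 in MeCN–H2O at 0 °C should give the racemic quinol F2, which is resolved by preparative chromatography on a chiral stationary phase (SFC). The (4S) enantiomer is 5 and continues in step 6; the (4R) enantiomer F3 is set aside.

3. Step 10. Enolate formation next to the phenoxide may be too slow, so that protodechlorination of the alkenyl–palladium species or base-induced decomposition wins over C–C bond formation. The fallback sets out from 16 and comes back at 17. Treatment with TBSOTf and Et3N in CH2Cl2 should give the silyl enol ether/aryl silyl ether F4. Pd(OAc)2, P(t-Bu)3 and Bu3SnF in toluene at 80 °C should then couple the tin enolate formed in the flask with the alkenyl chloride under neutral conditions to give the ring-closed 8-O-silyl ether F5. TBAF buffered with AcOH should finally free the phenol to give 17.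

**Further compounds**
F1 | step 7 | (4R)-3-(2-acetyl-3-hydroxy-5-methoxyphenyl)-2-chloro-5-[(4,4-diethoxybutyl)amino]-4-hydroxy-4-methylcyclohexa-2,5-dien-1-one | O=C1C=C(NCCCC(OCC)OCC)[C@](C)(O)C(c2cc(OC)cc(O)c2C(C)=O)=C1Cl
F2 | step 3 | racemic 3-bromo-2-chloro-4-hydroxy-5-methoxy-4-methylcyclohexa-2,5-dien-1-one | O=C1C=C(OC)C(C)(O)C(Br)=C1Cl
F3 | step 3 | (4R)-3-bromo-2-chloro-4-hydroxy-5-methoxy-4-methylcyclohexa-2,5-dien-1-one | O=C1C=C(OC)[C@@](C)(O)C(Br)=C1Cl
F4 | step 10 | bis-silylated 16 (aryl tert-butyldimethylsilyl ether and tert-butyldimethylsilyl enol ether of the acetyl group) | COC1=C2N3CCC[C@@H]3O[C@]2(C)C(c2cc(OC)cc(O[Si](C)(C)C(C)(C)C)c2C(=C)O[Si](C)(C)C(C)(C)C)=C(Cl)C1=O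
F5 | step 10 | 8-O-tert-butyldimethylsilyl ether of 17 | COC1=C2N3CCC[C@@H]3O[C@]2(C)C2=C(CC(=O)c3c(O[Si](C)(C)C(C)(C)C)cc(OC)cc32)C1=O
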